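(The runs stem from a simulated flask for an exercise, noise included.)

Saturday's run had 6.4% of the charge in chains at the first reading, less than Sunday's 13.1%, a ratio of 0.489. Your hunch that impurity simply subtracts from initiator gives 0.0357, so it fails for Saturday's.

common to all: free monomer 0.50 M
- Sunday's: initiator 5 mM; impurity 2.2 mM; run made earlier
- Saturday's: initiator 5 mM; impurity 4.9 mM; run made earlier
- Tuesday's: initiator 2.5 mM; impurity 3.3 mM; run made earlier
- flask: initiator 5.0 mM; impurity 3.3 mM; time 8.0 h

| run | time / h | monomer in chains / % | free monomer / % |
|---|---|---|---|
| Sunday's | 0.417 | 13.1 | 86.5 |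
| Sunday's | 0.667 | 18.9 | 80.2 |
| Sunday's | 1.33 | 32.1 | 67.0 |
| Sunday's | 2.50 | 45.2 | 54.1 |
| Sunday's | 5.00 | 53.9 | 44.1 |
| Saturday's | 0.417 | 6.4 | 93.0 |
| Saturday's | 1.33 | 17.8 | 80.6 |
| Saturday's | 2.00 | 25.0 | 73.1 |
| Saturday's | 3.00 | 33.2 | 65.4 |
| Saturday's | 5.00 | 42.8 | 55.0 |
| Tuesday's | 0.417 | 4.0 | 95.7 |
| Tuesday's | 0.667 | 6.1 | 93.5 |
| Tuesday's | 1.33 | 11.4 | 88.1 |
| Tuesday's | 2.50 | 19.2 | 79.5 |
| Tuesday's | 5.00 | 31.3 | 66.8 |

(each reading ± 0.3 percentage points)

- percentages count the free monomer that a species holds: one self-condensation product counts as two
- the average divides the monomer in chains by the number of chains begun, living and dead together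
- candidate steps: free monomer + initiator -> living end + monomer in chains; free monomer + living end -> monomer in chains + living end; monomer in chains + living end -> free monomer + living end; initiator + impurity -> spent initiator; 2 free monomer -> self-condensation product
- the earlier runs do not show the number of chains; that part of a forecast is a guess

* whether the average number of monomer units in a chain (chains begun, living or dead) reaches 60 by 8.0 h (no / yes)
* average number of monomer units in a chain (chains begun, living or dead) at 8.0 h

Saturday's free monomer at 5.00 h (55.0%) also sits close to Sunday's at 2.50 h (54.1%), a time ratio of 0.500. The early and late ratios, both read from scattered readings, nearly agree, so I freeze the living ends and take each run as a pseudo-first-order approach along one path at its own speed.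

Take the pace, a flask's living ends over Sunday's. Going straight between Sunday's and Saturday's impurity, I put the flask's pace at 0.792. The chain count is my guess, and it leans on the subtraction that failed for Saturday's: Sunday's 2.80 mM, with its impurity taken as used up, makes the flask's 2.22 mM. The flask's 8.0 h then equals 6.34 h of Sunday's, past her last reading at 5.00 h, which held 53.9% in chains. So I commit to a length of about 122 or a little above, well over 60.

The forecast says yes and 125, holding that “the living ends form early and then stay fixed”. The flask gives yes and 129.

    free monomer + initiator → living end + monomer in chains (k = 0.0546 M⁻¹ s⁻¹)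
    free monomer + living end → monomer in chains + living end, rate k2*[living end]*[free monomer] (k = 0.0570 M⁻¹ s⁻¹)
    monomer in chains + living end → free monomer + living end, rate k3*[living end] as long as [monomer in chains] is above zero (k = 0.0119 s⁻¹)
    initiator + impurity → spent initiator (k = 26.2 M⁻¹ s⁻¹)
    2 free monomer → self-condensation product (k = 2.09 × 10⁻⁶ M⁻¹ s⁻¹)

By 0.800 h the flask's initiator stood at 0% of its charge and its impurity at 12.9%, and the living end read 0.00213 M then and 0.00213 M at 8.00 h. Length 60 came at 1.32 h, which the pace puts at 1.05 h of Sunday's, between her 18.9% and 32.1% in chains. Saturday's 3.00 h at its pace is 1.47 h of Sunday's, just past her 1.33 h, and reads 33.2% against her 32.1%. In the flask, with each step taken net, monomer in chains was made 1.34 times as fast as it was used up at 3.16 h and 1.03 times at 8.00 h. At 80.0 h the flask's self-condensation product held 11.4% of the free monomer charged.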